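Iridoid numbering: C1 acyl acetal, O2, C3=C4 enol ether with C11 on C4, C5/C9 ring fusion, C6, C7 carbinol, C8 tertiary carbinol bearing C10. Ring A is the dihydropyran, ring B the cyclopentane.
Enabling feature: O7 and C10 lie cis (both beta) on the adjacent ring B carbons C7 and C8, so C7–C8–C10(=O)–O7 can be written as a cis-fused beta-lactone, a ring the target itself lacks.
Cuts, in order: the O1–acyl and O10–coumaroyl bonds, then C8–OH, then C7–C8 and O7–C10 together (aldol-lactonisation). Before that come C7=C10 (ozonolysis retron), C4–C11 (carbonylation) and C5–C6/C8–C9 (Diels-Alder).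
Forward: ring A comes first (Achmatowicz pyranone). A temporary cyclohexene is fused on and cleaved into two cis arms, then ring B and the beta-lactone close in one step and the lactone is reduced away.
Stereochemistry: C1 comes from a dynamic kinetic acylation, and C5/C9 from diene addition anti to the C1 alkoxy group. C7/C8 come from the key step and C8–OH from retention enforced by the four-membered ring. C1 is re-set under anomeric control, and the side-chain centre is bought in.

Key step: step 9

Assumption: beta is the ring face that carries H5 and H9. The sense of induction of the two isothioureas is assumed, and acid 26 is bought as the (S)-enantiomer.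

Step 1
Reactants: 1 furfuryl alcohol
Product: 2 6-hydroxy-2H-pyran-3(6H)-one (racemic lactol)
Conditions: NBS, NaHCO3, THF/H2O, 0 °C
Reagents that add atoms: water, O
Why: Achmatowicz rearrangement: bromonium-induced hydration of the furan gives a cis-enedione whose primary hydroxyl closes on the aldehyde, so C1, O2, C3, C4, C5 and C9 of ring A are in place at once, with C1 still racemic and labile.

Step 2
Reactants: 2 6-hydroxy-2H-pyran-3(6H)-one
Product: 3 (S)-5-oxo-5,6-dihydro-2H-pyran-2-yl 2-methylpropanoate
Conditions: (i-PrCO)2O, (S)-benzotetramisole [(2S)-2-phenyl-2,3-dihydroimidazo[2,1-b]benzothiazole] (5 mol %), i-Pr2NEt, CHCl3, 0 °C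
Reagents that add atoms: isobutyric anhydride, CC(C)C(=O)OC(=O)C(C)C
Why: Dynamic kinetic resolution by enantioselective acyl transfer: the lactol enantiomers interconvert through the open hydroxy enal, while the N-acyl isothiouronium ion should acylate only one enantiomer, which fixes C1.

Step 3
Reactants: 3 (S)-5-oxo-5,6-dihydro-2H-pyran-2-yl 2-methylpropanoate; 4 4-methoxybenzyl alcohol
Product: 5 (R)-6-(4-methoxybenzyloxy)-2H-pyran-3(6H)-one
Conditions: Pd2(dba)3·CHCl3 (2.5 mol %), PPh3 (10 mol %), CH2Cl2, 0 °C to rt
Reagents that add atoms: none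
Why: Tsuji-Trost allylic substitution at an anomeric centre: zerovalent palladium ionises the C1 ester anti, the alcohol attacks the pi-allyl complex anti to the metal at the carbon next to O2, and the double inversion carries the C1 configuration into an acetal that can later be removed under neutral oxidative conditions.

Step 4
Reactants: 6 but-3-en-2-one
Product: 7 2-(tert-butyldimethylsilyloxy)buta-1,3-diene
Conditions: TBSOTf, Et3N, Et2O, 0 °C
Reagents that add atoms: tert-butyldimethylsilyl triflate, CC(C)(C)[Si](C)(C)OS(=O)(=O)C(F)(F)F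
Why: Soft enolisation and O-silylation of a methyl ketone, which can only give the cross-conjugated 2-silyloxy diene.

Step 5
Reactants: 5 (R)-6-(4-methoxybenzyloxy)-2H-pyran-3(6H)-one; 7 2-(tert-butyldimethylsilyloxy)buta-1,3-diene
Product: 8 cis-fused 1-(4-methoxybenzyloxy)-7-(tert-butyldimethylsilyloxy)-4a,5,8,8a-tetrahydro-1H-isochromen-4(3H)-one (C1-OPMB beta; H5 and H9 beta; temporary ring C5-C6-C7=C10-C8-C9 with OTBS on C10)
Conditions: toluene, 2,6-di-tert-butyl-4-methylphenol (cat.), sealed tube, 120 °C
Reagents that add atoms: none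
Why: Thermal Diels-Alder reaction of a 6-alkoxypyranone: the nucleophilic CH2 terminus next to C-OSi bonds to the enone beta carbon C9 (para rule), suprafacial addition makes the C5-C6 and C9-C8 bonds cis, and the pseudo-axial C1 alkoxy group sends the diene to the opposite (alpha) face, which sets C5 and C9 and marks C10, not C7, with oxygen.

Step 6
Reactants: 8 cis-fused bicyclic ketone
Product: 10 C4 enol triflate (C3=C4-OTf; other centres as in 8), via potassium enolate 9 (not isolated)
Conditions: KN(SiMe3)2 (excess), THF, −78 °C, inverse addition of 8; then PhNTf2, −78 to 0 °C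
Reagents that add atoms: N-phenylbis(trifluoromethanesulfonimide), O=S(=O)(N(c1ccccc1)S(=O)(=O)C(F)(F)F)C(F)(F)F
Why: Kinetic enolate formation and O-triflation: the C3 methylene is less hindered and, being flanked by O2, more acidic than the tertiary ring-fusion H5, and adding the ketone to excess base leaves H5 untouched so the cis fusion is not epimerised.

Step 7
Reactants: 10 C4 enol triflate
Product: 11 methyl 1-(4-methoxybenzyloxy)-7-(tert-butyldimethylsilyloxy)-4a,5,8,8a-tetrahydro-1H-isochromene-4-carboxylate (C11 ester on C4; stereocentres as in 8)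
Conditions: Pd(OAc)2 (5 mol %), 1,3-bis(diphenylphosphino)propane, Et3N, CO (1 atm), MeOH/DMF, 40 °C
Reagents that add atoms: carbon monoxide, [C-]#[O+]; methanol, CO
Why: Palladium-catalysed alkoxycarbonylation of an enol triflate: oxidative addition to zerovalent palladium, CO insertion and methanolysis form C4-C11 and turn ring A into an acid-tolerant beta-alkoxyacrylate.

Step 8
Reactants: 11 silyl enol ether ester
Product: 13 seco aldehyde acid on ring A (C1-OPMB beta; C5-CH2CHO and C9-CH2CO2H both alpha), via silyl ester aldehyde 12 (not isolated)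
Conditions: O3 (to the Sudan Red 7B end point), CH2Cl2, −78 °C; Me2S; then THF/H2O/AcOH, 0 °C to rt
Reagents that add atoms: ozone, [O-][O+]=O
Why: Ozonolysis of a silyl enol ether: the electron-rich C7=C10 bond should react far faster than the push-pull C3=C4 bond or the anisyl ring, the primary ozonide splits into the C10 silyl ester and the C7 carbonyl oxide, and reduction plus mild hydrolysis leave the two cis arms already differentiated as acid and aldehyde.

Step 9
Reactants: 13 seco aldehyde acid
Product: 15 tricyclic beta-lactone (O7 and C10 beta; H7 and H8 alpha; H5 and H9 beta; C1-OPMB beta), via acylammonium ion 14 (not isolated)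
Conditions: 2-chloro-1-methylpyridinium iodide, (R)-homobenzotetramisole [(2R)-2-phenyl-3,4-dihydro-2H-pyrimido[2,1-b]benzothiazole] (20 mol %), i-Pr2NEt, MeCN/CH2Cl2, rt, slow addition of 13
Reagents that add atoms: none
Why: The carboxylate of 13 displaces chloride from the pyridinium salt, the isothiourea takes over the acyl group to give 14, and i-Pr2NEt removes one H8 to form the (Z)-ammonium enolate, held flat by its O–S contact. This is a nucleophile-catalysed aldol-lactonisation, a reaction type established for aldehyde acids that give cyclopentane-fused beta-lactones. Ring B closes by a 5-exo-trig (enolexo) aldol that forms C7–C8, and the beta-lactone closes by a 4-exo-trig acyl substitution in which the C7 alkoxide forms O7–C10 and releases the catalyst. C8 is controlled by the substrate, which places the bulky acylammonium group on the convex beta face away from C1 and ring A, and by the pseudo-axial phenyl group of the (R)-catalyst, which leaves the same (Si) face of the enolate open. C7 is controlled by the four-membered ring itself, because only the aldolate with O7 cis to C10 can lactonise while the other reverts by retro-aldol. The step needs enolisation at C8 despite the acidic C6 aldehyde protons, which the onium group on C10 secures, and cyclisation ahead of intermolecular aldol, which the cis arms on C5 and C9 and slow addition at high dilution secure.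

Step 10
Reactants: 15 tricyclic beta-lactone
Product: 17 8-hydroxy beta-lactone (C8-OH alpha; O7 and C10 beta), via lithium enolate 16 (not isolated)
Conditions: LiN(i-Pr)2, THF, −78 °C; 2-(phenylsulfonyl)-3-phenyloxaziridine, −78 °C; AcOH quench at −78 °C
Reagents that add atoms: 2-(phenylsulfonyl)-3-phenyloxaziridine, O=S(=O)(N1OC1c1ccccc1)c1ccccc1
Why: Proposed new method: the amide base removes H8, the only enolisable proton, and at −78 °C enolate 16 should persist because its C7–O7 bond lies in the nodal plane of the enolate pi system and cannot be expelled; oxygen transfer from the N-sulfonyloxaziridine (Davis oxidation) can then only occur on the alpha face vacated by H8, since a four-membered ring trans-fused to ring B is out of geometric reach, so C8–OH forms with retention; the closest known reactions are C-alkylation of beta-lactone enolates and Davis hydroxylation of gamma- and delta-lactone enolates.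

Step 11
Reactants: 17 8-hydroxy beta-lactone
Product: 18 tetraol (C7-OH beta; C8-OH alpha; C10-OH; C11-OH; C1-OPMB beta)
Conditions: i-Bu2AlH (excess), CH2Cl2, −78 to −20 °C; aq. potassium sodium tartrate
Reagents that add atoms: none
Why: Hydride reduction of a beta-lactone to a 1,3-diol together with 1,2-reduction of the conjugated ester, both by acyl C–O cleavage only, so C7 and C8 keep their configuration.

Step 12
Reactants: 18 tetraol
Product: 19 C11 enal triol
Conditions: MnO2, CH2Cl2, rt
Reagents that add atoms: none
Why: Allylic alcohol oxidation with MnO2, which touches only C11–OH, thereby distinguishes C11 from the other primary alcohol C10 and restores push-pull stabilisation of ring A for the later acetal chemistry.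

Step 13
Reactants: 20 (E)-4-hydroxycinnamic acid
Product: 22 (E)-4-(tert-butyldimethylsilyloxy)cinnamic acid, via bis-silyl derivative 21 (not isolated)
Conditions: TBSCl, imidazole, DMF, rt; then AcOH/THF/H2O, rt
Reagents that add atoms: tert-butyldimethylsilyl chloride, CC(C)(C)[Si](C)(C)Cl
Why: Exhaustive silylation followed by selective solvolysis of the far more labile silyl ester, which leaves the aryl silyl ether and the (E)-alkene intact.

Step 14
Reactants: 19 C11 enal triol; 22 (E)-4-(tert-butyldimethylsilyloxy)cinnamic acid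
Product: 23 10-O-(4-silyloxycinnamoyl) enal diol
Conditions: N,N'-diisopropylcarbodiimide, DMAP (cat.), CH2Cl2, 0 °C
Reagents that add atoms: none
Why: Steglich esterification, selective for the only primary hydroxyl (C10) over the secondary C7 and tertiary C8 hydroxyls.

Step 15
Reactants: 23 10-O-(4-silyloxycinnamoyl) enal diol
Product: 24 7-O-triethylsilyl ether of 23
Conditions: TESCl, imidazole, DMF, 0 °C
Reagents that add atoms: triethylsilyl chloride, CC[Si](Cl)(CC)CC
Why: Silyl ether formation at the secondary C7–OH under conditions that leave the tertiary C8–OH free and, unlike silyl triflates, do not ionise the C1 acetal.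

Step 16
Reactants: 24 7-O-triethylsilyl ether
Product: 25 C1 lactol (drawn as the beta anomer)
Conditions: DDQ, CH2Cl2/pH 7 buffer, 0 °C
Reagents that add atoms: none
Why: Oxidative cleavage of a 4-methoxybenzyl acetal: hydride abstraction from the benzylic CH2 and hydrolysis release the lactol at neutral pH, the formyl-deactivated enol ether and the silyl ethers being inert, and C1 becomes labile again.

Step 17
Reactants: 25 C1 lactol; 26 (S)-3-methylpentanoic acid
Product: 27 C1 beta (S)-3-methylpentanoate
Conditions: N,N'-diisopropylcarbodiimide, DMAP (cat.), CH2Cl2, 0 °C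
Reagents that add atoms: none
Why: Steglich esterification of a lactol: the anomers equilibrate, and the beta hydroxyl, pseudo-axial (anomeric effect) and trans to the C9–C8 bond, is the one that should be acylated while the hindered C8–OH stays free, which sets C1 as in the target.

Step 18
Reactants: 27 C1 beta (S)-3-methylpentanoate
Product: 28 desilylated C11 enal
Conditions: HF·pyridine, pyridine, THF, 0 °C to rt
Reagents that add atoms: none
Why: Fluoride-mediated cleavage of the alkyl and aryl silyl ethers, done while the C4 formyl group still deactivates the enol ether and the acyl acetal towards ionisation.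

Step 19
Reactants: 28 desilylated C11 enal
Product: 29 CNP0241834.1
Conditions: NaBH4, CeCl3·7H2O, MeOH/THF, −78 °C; aq. NH4Cl
Reagents that add atoms: none
Why: Luche reduction: the hard borohydride species adds 1,2 to the vinylogous formate at low temperature and leaves the acyl acetal, the cinnamate ester and its double bond untouched.

Compound list
1 | furfuryl alcohol | OCc1ccco1 | starting material
2 | 6-hydroxy-2H-pyran-3(6H)-one (racemic) | OC1OCC(=O)C=C1 | intermediate
3 | (S)-5-oxo-5,6-dihydro-2H-pyran-2-yl 2-methylpropanoate | CC(C)C(=O)O[C@@H]1OCC(=O)C=C1 | intermediate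
4 | 4-methoxybenzyl alcohol | COc1ccc(CO)cc1 | starting material
5 | (R)-6-(4-methoxybenzyloxy)-2H-pyran-3(6H)-one | COc1ccc(CO[C@@H]2OCC(=O)C=C2)cc1 | intermediate
6 | but-3-en-2-one | CC(=O)C=C | starting material
7 | 2-(tert-butyldimethylsilyloxy)buta-1,3-diene | C=CC(=C)O[Si](C)(C)C(C)(C)C | intermediate
8 | cis-fused Diels-Alder ketone | COc1ccc(CO[C@@H]2OCC(=O)[C@H]3CC=C(O[Si](C)(C)C(C)(C)C)C[C@@H]23)cc1 | intermediate
9 | potassium C3=C4 enolate of 8 | [K+].COc1ccc(CO[C@@H]2OC=C([O-])[C@H]3CC=C(O[Si](C)(C)C(C)(C)C)C[C@@H]23)cc1 | intermediate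
10 | C4 enol triflate | COc1ccc(CO[C@@H]2OC=C(OS(=O)(=O)C(F)(F)F)[C@H]3CC=C(O[Si](C)(C)C(C)(C)C)C[C@@H]23)cc1 | intermediate
11 | C4 methyl ester with silyl enol ether | COc1ccc(CO[C@@H]2OC=C(C(=O)OC)[C@H]3CC=C(O[Si](C)(C)C(C)(C)C)C[C@@H]23)cc1 | intermediate
12 | C10 silyl ester C7 aldehyde | COc1ccc(CO[C@@H]2OC=C(C(=O)OC)[C@@H](CC=O)[C@H]2CC(=O)O[Si](C)(C)C(C)(C)C)cc1 | intermediate
13 | seco aldehyde acid (key-step precursor) | COc1ccc(CO[C@@H]2OC=C(C(=O)OC)[C@@H](CC=O)[C@H]2CC(=O)O)cc1 | intermediate
14 | C10 acylammonium ion of (R)-homobenzotetramisole | COc1ccc(CO[C@@H]2OC=C(C(=O)OC)[C@@H](CC=O)[C@H]2CC(=O)[N+]2=C3Sc4ccccc4N3CC[C@@H]2c2ccccc2)cc1 | intermediate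
15 | tricyclic beta-lactone (key-step product) | COc1ccc(CO[C@@H]2OC=C(C(=O)OC)[C@H]3C[C@@H]4OC(=O)[C@@H]4[C@@H]23)cc1 | intermediate
16 | lithium enolate of 15 | [Li+].COc1ccc(CO[C@@H]2OC=C(C(=O)OC)[C@H]3C[C@@H]4OC([O-])=C4[C@@H]23)cc1 | intermediate
17 | 8-hydroxy beta-lactone | COc1ccc(CO[C@@H]2OC=C(C(=O)OC)[C@H]3C[C@@H]4OC(=O)[C@]4(O)[C@@H]23)cc1 | intermediate
18 | tetraol | COc1ccc(CO[C@@H]2OC=C(CO)[C@H]3C[C@H](O)[C@](O)(CO)[C@@H]23)cc1 | intermediate
19 | C11 enal triol | COc1ccc(CO[C@@H]2OC=C(C=O)[C@H]3C[C@H](O)[C@](O)(CO)[C@@H]23)cc1 | intermediate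
20 | (E)-4-hydroxycinnamic acid | OC(=O)/C=C/c1ccc(O)cc1 | starting material
21 | tert-butyldimethylsilyl (E)-4-(tert-butyldimethylsilyloxy)cinnamate | CC(C)(C)[Si](C)(C)Oc1ccc(/C=C/C(=O)O[Si](C)(C)C(C)(C)C)cc1 | intermediate
22 | (E)-4-(tert-butyldimethylsilyloxy)cinnamic acid | CC(C)(C)[Si](C)(C)Oc1ccc(/C=C/C(=O)O)cc1 | intermediate
23 | 10-O-(4-silyloxycinnamoyl) enal diol | COc1ccc(CO[C@@H]2OC=C(C=O)[C@H]3C[C@H](O)[C@](O)(COC(=O)/C=C/c4ccc(O[Si](C)(C)C(C)(C)C)cc4)[C@@H]23)cc1 | intermediate
24 | 7-O-triethylsilyl ether of 23 | COc1ccc(CO[C@@H]2OC=C(C=O)[C@H]3C[C@H](O[Si](CC)(CC)CC)[C@](O)(COC(=O)/C=C/c4ccc(O[Si](C)(C)C(C)(C)C)cc4)[C@@H]23)cc1 | intermediate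
25 | C1 lactol | O[C@@H]1OC=C(C=O)[C@H]2C[C@H](O[Si](CC)(CC)CC)[C@](O)(COC(=O)/C=C/c3ccc(O[Si](C)(C)C(C)(C)C)cc3)[C@@H]12 | intermediate
26 | (S)-3-methylpentanoic acid | CC[C@H](C)CC(=O)O | starting material
27 | C1 beta (S)-3-methylpentanoate, bis-silylated | CC[C@H](C)CC(=O)O[C@@H]1OC=C(C=O)[C@H]2C[C@H](O[Si](CC)(CC)CC)[C@](O)(COC(=O)/C=C/c3ccc(O[Si](C)(C)C(C)(C)C)cc3)[C@@H]12 | intermediate
28 | desilylated C11 enal | CC[C@H](C)CC(=O)O[C@@H]1OC=C(C=O)[C@H]2C[C@H](O)[C@](O)(COC(=O)/C=C/c3ccc(O)cc3)[C@@H]12 | intermediate
29 | CNP0241834.1 | CC[C@H](C)CC(=O)O[C@@H]1OC=C(CO)[C@H]2C[C@H](O)[C@](O)(COC(=O)/C=C/c3ccc(O)cc3)[C@@H]12 | target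

Total step count: 19. Longest linear sequence: 17 (steps 1–3, 5–12 and 14–19).

Steps most likely to fail

Step 10. The strained enolate may open by beta-elimination, or the amide base may attack the lactone carbonyl, before oxygen transfer takes place.
- The fallback uses only known ester-enolate chemistry. It sets out from 15 and returns at 24.
- The lactone is opened with K2CO3 in MeOH at 0 °C to the cis hydroxy diester F1, which is silylated (TESCl, imidazole, DMF) to the triethylsilyl ether F2.
- The ordinary ester enolate (KN(SiMe3)2, THF, −78 °C) undergoes Davis oxidation with the same oxaziridine to the tertiary alcohol F3. The reagent should enter the alpha face, anti to the neighbouring beta silyloxy group.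
- i-Bu2AlH reduces both esters to the triol F4, and MnO2 gives the enal diol F5.
- Carbodiimide/DMAP coupling of F5 with 22 at O10 gives 24, so step 15 is no longer needed.

Step 9. Facial selectivity at C8 may be poor, or intermolecular aldol condensation may outrun the cyclisation.
- The fallback forms the same two bonds in separate operations. It sets out from 13 and returns at 15.
- The acid is converted (PhSH, N,N'-diisopropylcarbodiimide, DMAP cat.) into the S-phenyl thioester F6.
- Soft enolisation with MgBr2·OEt2 and i-Pr2NEt in CH2Cl2 triggers a direct, reversible intramolecular thioester aldol to the cis hydroxy thioester F7.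
- Thiophilic activation with AgO2CCF3 in MeCN closes O7–C10.

Step 17. Ring–chain tautomerism of the lactol under basic acyl-transfer conditions may lead to acylation of the open enol, epimerisation at C9 or poor anomeric selectivity.
- The fallback reverses the polarity at C1. It sets out from 25 and returns at 27.
- Cl3CCN with catalytic DBU in CH2Cl2 at 0 °C gives the trichloroacetimidate F8.
- F8 is then treated with free acid 26 in CH2Cl2 without base. The acid protonates the imidate, and the carboxylate should add to the oxocarbenium ion along the axial trajectory on the beta face, trans to the C9–C8 bond.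

Further compounds
F1 | step 10 | cis 7-hydroxy C10/C11 dimethyl diester | COc1ccc(CO[C@@H]2OC=C(C(=O)OC)[C@H]3C[C@H](O)[C@H](C(=O)OC)[C@@H]23)cc1
F2 | step 10 | 7-O-triethylsilyl ether of F1 | COc1ccc(CO[C@@H]2OC=C(C(=O)OC)[C@H]3C[C@H](O[Si](CC)(CC)CC)[C@H](C(=O)OC)[C@@H]23)cc1
F3 | step 10 | 8-alpha-hydroxy diester | COc1ccc(CO[C@@H]2OC=C(C(=O)OC)[C@H]3C[C@H](O[Si](CC)(CC)CC)[C@](O)(C(=O)OC)[C@@H]23)cc1
F4 | step 10 | 7-O-triethylsilyl triol | COc1ccc(CO[C@@H]2OC=C(CO)[C@H]3C[C@H](O[Si](CC)(CC)CC)[C@](O)(CO)[C@@H]23)cc1
F5 | step 10 | 7-O-triethylsilyl C11 enal diol | COc1ccc(CO[C@@H]2OC=C(C=O)[C@H]3C[C@H](O[Si](CC)(CC)CC)[C@](O)(CO)[C@@H]23)cc1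
F6 | step 9 | S-phenyl thioester of 13 | COc1ccc(CO[C@@H]2OC=C(C(=O)OC)[C@@H](CC=O)[C@H]2CC(=O)Sc2ccccc2)cc1
F7 | step 9 | cis 7-hydroxy C10 S-phenyl thioester | COc1ccc(CO[C@@H]2OC=C(C(=O)OC)[C@H]3C[C@H](O)[C@H](C(=O)Sc4ccccc4)[C@@H]23)cc1
F8 | step 17 | C1 trichloroacetimidate of 25 | N=C(O[C@@H]1OC=C(C=O)[C@H]2C[C@H](O[Si](CC)(CC)CC)[C@](O)(COC(=O)/C=C/c3ccc(O[Si](C)(C)C(C)(C)C)cc3)[C@@H]12)C(Cl)(Cl)Cl
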